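**Plan**

1. Chamigrane numbering: spiro carbon C6; ring B = C1–C6 (Br on C2, Cl and Me on C3); ring A = C6–C11 (C7=C14H2, Br on C10, CMe2 = C11). The retrosynthesis cuts C1–C6 last (together with C14–Si), then C7–C14, the C2–Br/C3–Cl pair, C3–C4 and C4=C5, and in ring A C6–C11 and C8–C9.
2. Forward: prenol → bromochloride building block → acetoacetate chain → ring A by stereospecific bromonium cyclization. The β-keto ester becomes an enol triflate (C7) and a vinyl group (C5/C4); a B-alkyl Suzuki coupling adds the (Z)-allylic alcohol, which is bromochlorinated; the triflate is exchanged for CH2SiMe3; ring B closes last and gives the target directly.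
3. Enabling feature: the C2 bromide of ring B is vicinal to C1, the CH2 bonded to the spiro carbon, and the C7=C14 methylene of ring A is bonded to the same spiro carbon. The target is therefore the SE2' product of a C6=C7–C14–Si allylsilane and a C1–C2 bromonium ion; the β-silyl C7 cation is the counterpart of the chamigrenyl cation of the biosynthesis, reached here from ring A.
4. Closing ring B on the preformed trans-bromochloride lets the ring form in the chair with equatorial halogens, whereas bromochlorination of a ring B alkene would have to place the C2 bromine axial and syn to the CMe2 arm.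
5. Stereochemistry: C10 and C2/C3 come from one ligand-controlled bromochlorination of allylic alcohols used twice (C10 relayed through a bromonium ion of fixed configuration, C2/C3 by anti addition to the (Z)-alkene). C6 is set in the ring closure by the chair transition state, reinforced by ring A.

Key step: step 13

Assumption: in steps 1 and 11 the ligand antipode that gives the (S)-configured C–Br centre is used, and the sense of induction is taken to be the same for both allylic alcohols.

**Step 1**
Reactants: 1 3-methylbut-2-en-1-ol (prenol)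
Product: 2 (2S)-2-bromo-3-chloro-3-methylbutan-1-ol
Conditions: NBS, ClTi(OiPr)3, chiral tridentate Schiff-base ligand (20 mol %), hexanes, −20 °C
Reagents that add atoms: N-bromosuccinimide O=C1CCC(=O)N1Br; chlorotitanium triisopropoxide CC(C)O[Ti](Cl)(OC(C)C)OC(C)C
Why: Catalytic enantioselective bromochlorination of an allylic alcohol, in which the titanium-bound alkoxide directs ligand-controlled anti addition of Br (from NBS) to C2 and of chloride (from titanium) to the tertiary carbon, setting the (S) C–Br centre that becomes C10.

**Step 2**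
Reactants: 2 (2S)-2-bromo-3-chloro-3-methylbutan-1-ol
Product: 3 (2S)-2-bromo-3-chloro-3-methylbutyl trifluoromethanesulfonate
Conditions: Tf2O, 2,6-lutidine, CH2Cl2, −78 °C
Reagents that add atoms: trifluoromethanesulfonic anhydride O=S(=O)(OS(=O)(=O)C(F)(F)F)C(F)(F)F
Why: O-sulfonylation of a primary alcohol with a hindered base at low temperature should give the triflate without displacement or elimination and leaves the stereocentre untouched.

**Step 3**
Reactants: 3 (2S)-2-bromo-3-chloro-3-methylbutyl trifluoromethanesulfonate; 4 methyl acetoacetate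
Product: 6 methyl (6S)-6-bromo-7-chloro-7-methyl-3-oxooctanoate, via acetoacetate dianion 5 (not isolated)
Conditions: 4, NaH then n-BuLi, THF, 0 °C; then 3, −78 → −40 °C
Reagents that add atoms: none
Why: γ-Alkylation of an acetoacetate dianion, whose terminal carbanion is the more nucleophilic site, by SN2 displacement of the primary triflate at low temperature; the C–Br centre is not involved.

**Step 4**
Reactants: 6 methyl (6S)-6-bromo-7-chloro-7-methyl-3-oxooctanoate
Product: 7 methyl (3S)-3-bromo-2,2-dimethyl-6-oxocyclohexane-1-carboxylate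
Conditions: (CF3)2CHOH (HFIP), 23 → 40 °C
Reagents that add atoms: none
Why: Stereospecific solvolytic bromonium cyclization: the tertiary chloride ionises with anti participation of the neighbouring bromine and the enol carbon of the β-keto ester opens the bromonium ion at the tertiary carbon (six-membered ring, bond C6–C11), so the C–Br configuration is retained, while the new α-centre is epimerisable and becomes sp2 in step 5.

**Step 5**
Reactants: 7 methyl (3S)-3-bromo-2,2-dimethyl-6-oxocyclohexane-1-carboxylate
Product: 8 methyl (5S)-5-bromo-6,6-dimethyl-2-(trifluoromethanesulfonyloxy)cyclohex-1-ene-1-carboxylate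
Conditions: Tf2O, iPr2NEt, CH2Cl2, −78 → 0 °C
Reagents that add atoms: trifluoromethanesulfonic anhydride O=S(=O)(OS(=O)(=O)C(F)(F)F)C(F)(F)F
Why: Enol triflate formation from a β-keto ester, where the ester fixes the double bond between C6 and C7 and so stores the position of the later allylsilane regiospecifically.

**Step 6**
Reactants: 8 methyl (5S)-5-bromo-6,6-dimethyl-2-(trifluoromethanesulfonyloxy)cyclohex-1-ene-1-carboxylate
Product: 9 (4S)-4-bromo-2-(hydroxymethyl)-3,3-dimethylcyclohex-1-en-1-yl trifluoromethanesulfonate
Conditions: iBu2AlH, CH2Cl2, −78 °C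
Reagents that add atoms: none
Why: 1,2-Reduction of an α,β-unsaturated ester to the allylic alcohol with an aluminium hydride, under which the vinyl triflate and the hindered secondary bromide are inert.

**Step 7**
Reactants: 9 (4S)-4-bromo-2-(hydroxymethyl)-3,3-dimethylcyclohex-1-en-1-yl trifluoromethanesulfonate
Product: 10 (4S)-4-bromo-2-formyl-3,3-dimethylcyclohex-1-en-1-yl trifluoromethanesulfonate
Conditions: Dess–Martin periodinane, CH2Cl2, 0 → 23 °C
Reagents that add atoms: none
Why: Dess–Martin oxidation of a primary allylic alcohol to the enal under nearly neutral conditions.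

**Step 8**
Reactants: 10 (4S)-4-bromo-2-formyl-3,3-dimethylcyclohex-1-en-1-yl trifluoromethanesulfonate
Product: 11 (4S)-4-bromo-2-ethenyl-3,3-dimethylcyclohex-1-en-1-yl trifluoromethanesulfonate
Conditions: Ph3PCH3Br, KN(SiMe3)2, THF, −78 → 0 °C
Reagents that add atoms: methyltriphenylphosphonium bromide C[P+](c1ccccc1)(c1ccccc1)c1ccccc1.[Br-]
Why: Wittig methylenation with a non-stabilised ylide, which adds to the aldehyde far faster than to the vinylogous sulfonate and supplies C4.

**Step 9**
Reactants: 12 but-2-yn-1-ol
Product: 14 (2Z)-3-iodobut-2-en-1-ol, via cyclic alkenylaluminate 13 (not isolated)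
Conditions: NaAlH2(OCH2CH2OMe)2, THF, 0 → 23 °C; then I2, THF, −78 °C
Reagents that add atoms: iodine II
Why: Alkoxide-directed trans-hydroalumination of a propargylic alcohol places aluminium cis to the CH2O group in a five-membered aluminate, and iodinolysis with retention fixes the (Z) geometry.

**Step 10**
Reactants: 11 (4S)-4-bromo-2-ethenyl-3,3-dimethylcyclohex-1-en-1-yl trifluoromethanesulfonate; 14 (2Z)-3-iodobut-2-en-1-ol
Product: 16 (4S)-4-bromo-2-[(3Z)-5-hydroxy-3-methylpent-3-en-1-yl]-3,3-dimethylcyclohex-1-en-1-yl trifluoromethanesulfonate, via B-alkyl-9-BBN adduct 15 (not isolated)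
Conditions: 9-BBN, THF, 0 → 23 °C; then 14, PdCl2(dppf), AsPh3, Cs2CO3, DMF–H2O, 23 °C
Reagents that add atoms: none
Why: Anti-Markovnikov hydroboration of the monosubstituted vinyl group followed by B-alkyl Suzuki–Miyaura coupling, in which the vinyl iodide should undergo oxidative addition much faster than the hindered tetrasubstituted vinyl triflate and couples with retention of the (Z) geometry.

**Step 11**
Reactants: 16 (4S)-4-bromo-2-[(3Z)-5-hydroxy-3-methylpent-3-en-1-yl]-3,3-dimethylcyclohex-1-en-1-yl trifluoromethanesulfonate
Product: 17 (4S)-4-bromo-2-[(3S,4S)-4-bromo-3-chloro-5-hydroxy-3-methylpentyl]-3,3-dimethylcyclohex-1-en-1-yl trifluoromethanesulfonate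
Conditions: NBS, ClTi(OiPr)3, chiral tridentate Schiff-base ligand (20 mol %), hexanes–CH2Cl2, −20 °C
Reagents that add atoms: N-bromosuccinimide O=C1CCC(=O)N1Br; chlorotitanium triisopropoxide CC(C)O[Ti](Cl)(OC(C)C)OC(C)C
Why: The same catalytic enantioselective bromochlorination as in step 1: ligand-controlled anti addition of Br to C2 and Cl to the tertiary C3 of the (Z)-allylic alcohol gives the (2S,3S) pair, while the electron-poor enol triflate alkene should not react with NBS.

**Step 12**
Reactants: 17 (4S)-4-bromo-2-[(3S,4S)-4-bromo-3-chloro-5-hydroxy-3-methylpentyl]-3,3-dimethylcyclohex-1-en-1-yl trifluoromethanesulfonate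
Product: 18 (2S,3S)-2-bromo-5-[(5S)-5-bromo-6,6-dimethyl-2-(trimethylsilylmethyl)cyclohex-1-en-1-yl]-3-chloro-3-methylpentan-1-ol
Conditions: Me3SiCH2MgCl, ZnCl2, THF, 0 °C; then 17, Pd(PPh3)4 (5 mol %), THF, 23 → 40 °C; organozinc in excess (3 equiv)
Reagents that add atoms: (trimethylsilyl)methylmagnesium chloride C[Si](C)(C)C[Mg]Cl
Why: Negishi coupling of the vinyl triflate under zerovalent palladium catalysis gives the allylsilane; the weakly basic organozinc should spare the bromohydrin and the halides, and the unactivated alkyl halides should not undergo oxidative addition at this temperature.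

**Step 13**
Reactants: 18 (2S,3S)-2-bromo-5-[(5S)-5-bromo-6,6-dimethyl-2-(trimethylsilylmethyl)cyclohex-1-en-1-yl]-3-chloro-3-methylpentan-1-ol
Product: 20 (2S,6S,8S,9S)-2,8-dibromo-9-chloro-1,1,9-trimethyl-5-methylidenespiro[5.5]undecane, via primary triflate 19 (not isolated)
Conditions: Tf2O, 2,6-di-tert-butyl-4-methylpyridine, CH2Cl2, −78 °C; then HFIP, −40 → 0 °C
Reagents that add atoms: none
Why: Proposed new method: the primary alcohol is converted into its triflate, which ionises at low temperature with anti participation of the vicinal C2 bromine to a C1–C2 bromonium ion (or is displaced directly); the tetrasubstituted allylsilane carbon C6 attacks the primary carbon C1 and the β-silyl cation at C7 loses the silyl group to HFIP, so that the C1–C6 bond, the spiro stereocentre and the C7=C14 methylene arise in one event. The closest known reaction types are the allylsilane-terminated cation–olefin (Hosomi–Sakurai type) spirocyclization and the anchimerically assisted solvolysis of β-bromoalkyl sulfonates, together with the bromonium capture of step 4. Ring B closes in a 6-exo-tet manner with respect to the triflate, that is by endo opening of the bromonium ion at its primary terminus, and exo with respect to the allylsilane double bond. The spiro centre C6 is set by a chair transition state in which the C2 bromine (anti to the forming bond, as bromonium opening requires) and the C3 chlorine are equatorial, the C3 methyl is axial, the flat C7 arm is axial and the bulky CMe2 arm is equatorial; ring A should reinforce this, because C1 adds to C6 anti to the pseudoaxial C11 methyl, that is trans to the equatorial C10 bromine. The step needs attack at C1 and not at C2 (secured by the hindered, chlorine-deactivated C2), ionisation of the triflate and not of the C3 tertiary chloride (secured by the far better leaving group, the low temperature and the short exposure to HFIP), and desilylation in place of proton loss (secured by the β-silicon effect, which allows only the exocyclic alkene); the centres C2, C3 and C10 are not touched.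

**Compound list**

1 | 3-methylbut-2-en-1-ol (prenol) | CC(C)=CCO | starting material
2 | (2S)-2-bromo-3-chloro-3-methylbutan-1-ol | OC[C@H](Br)C(C)(C)Cl | intermediate
3 | (2S)-2-bromo-3-chloro-3-methylbutyl trifluoromethanesulfonate | O=S(=O)(OC[C@H](Br)C(C)(C)Cl)C(F)(F)F | intermediate
4 | methyl acetoacetate (methyl 3-oxobutanoate) | COC(=O)CC(C)=O | starting material
5 | methyl acetoacetate dianion (lithium sodium salt) | [Li+].[Na+].[CH2-]C(=O)[CH-]C(=O)OC | intermediate (not isolated)
6 | methyl (6S)-6-bromo-7-chloro-7-methyl-3-oxooctanoate | COC(=O)CC(=O)CC[C@H](Br)C(C)(C)Cl | intermediate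
7 | methyl (3S)-3-bromo-2,2-dimethyl-6-oxocyclohexane-1-carboxylate (C1 epimers, in equilibrium with the enol) | COC(=O)C1C(=O)CC[C@H](Br)C1(C)C | intermediate
8 | methyl (5S)-5-bromo-6,6-dimethyl-2-(trifluoromethanesulfonyloxy)cyclohex-1-ene-1-carboxylate | COC(=O)C1=C(OS(=O)(=O)C(F)(F)F)CC[C@H](Br)C1(C)C | intermediate
9 | (4S)-4-bromo-2-(hydroxymethyl)-3,3-dimethylcyclohex-1-en-1-yl trifluoromethanesulfonate | OCC1=C(OS(=O)(=O)C(F)(F)F)CC[C@H](Br)C1(C)C | intermediate
10 | (4S)-4-bromo-2-formyl-3,3-dimethylcyclohex-1-en-1-yl trifluoromethanesulfonate | O=CC1=C(OS(=O)(=O)C(F)(F)F)CC[C@H](Br)C1(C)C | intermediate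
11 | (4S)-4-bromo-2-ethenyl-3,3-dimethylcyclohex-1-en-1-yl trifluoromethanesulfonate | C=CC1=C(OS(=O)(=O)C(F)(F)F)CC[C@H](Br)C1(C)C | intermediate
12 | but-2-yn-1-ol | CC#CCO | starting material
13 | cyclic alkenylaluminate, sodium 2,2-bis(2-methoxyethoxy)-3-methyl-2,5-dihydro-1,2-oxaaluminol-2-uide | [Na+].CC1=CCO[Al-]1(OCCOC)OCCOC | intermediate (not isolated)
14 | (2Z)-3-iodobut-2-en-1-ol | C/C(I)=C/CO | intermediate
15 | (4S)-4-bromo-2-[2-(9-borabicyclo[3.3.1]nonan-9-yl)ethyl]-3,3-dimethylcyclohex-1-en-1-yl trifluoromethanesulfonate | C1CCC2CCCC1B2CCC1=C(OS(=O)(=O)C(F)(F)F)CC[C@H](Br)C1(C)C | intermediate (not isolated)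
16 | (4S)-4-bromo-2-[(3Z)-5-hydroxy-3-methylpent-3-en-1-yl]-3,3-dimethylcyclohex-1-en-1-yl trifluoromethanesulfonate | OC/C=C(C)\CCC1=C(OS(=O)(=O)C(F)(F)F)CC[C@H](Br)C1(C)C | intermediate
17 | (4S)-4-bromo-2-[(3S,4S)-4-bromo-3-chloro-5-hydroxy-3-methylpentyl]-3,3-dimethylcyclohex-1-en-1-yl trifluoromethanesulfonate | OC[C@H](Br)[C@@](C)(Cl)CCC1=C(OS(=O)(=O)C(F)(F)F)CC[C@H](Br)C1(C)C | intermediate
18 | (2S,3S)-2-bromo-5-[(5S)-5-bromo-6,6-dimethyl-2-(trimethylsilylmethyl)cyclohex-1-en-1-yl]-3-chloro-3-methylpentan-1-ol | OC[C@H](Br)[C@@](C)(Cl)CCC1=C(C[Si](C)(C)C)CC[C@H](Br)C1(C)C | intermediate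
19 | (2S,3S)-2-bromo-5-[(5S)-5-bromo-6,6-dimethyl-2-(trimethylsilylmethyl)cyclohex-1-en-1-yl]-3-chloro-3-methylpentyl trifluoromethanesulfonate | O=S(=O)(OC[C@H](Br)[C@@](C)(Cl)CCC1=C(C[Si](C)(C)C)CC[C@H](Br)C1(C)C)C(F)(F)F | intermediate (not isolated)
20 | (2S,6S,8S,9S)-2,8-dibromo-9-chloro-1,1,9-trimethyl-5-methylidenespiro[5.5]undecane | C=C1CC[C@H](Br)C(C)(C)[C@]12CC[C@](C)(Cl)[C@@H](Br)C2 | target

**Step count and risks**

Total step count: 13. Longest linear sequence: 12 (steps 1–8 and 10–13).

Steps most likely to fail:

Step 13 (Proposed new method). The ring closure may be overtaken by ionisation of the C3 tertiary chloride, by attack of C6 at C2 to give a five-membered ring, by protodesilylation before the C–C bond forms, or it may show poor facial selectivity at C6. The fallback uses known chemistry, sets out from 17 and returns at 20. The primary alcohol of 17 is tosylated (TsCl, pyridine, 0 °C) to the tosylate F1. MeLi (THF, −78 °C) attacks the sulfur of the enol triflate and releases the regiodefined lithium enolate F2. On warming in THF–DMPU this should close ring B by intramolecular 6-exo-tet C-alkylation, through the same chair, to the spiro ketone F3. Methylenation of the hindered ketone with Cp2TiMe2 (toluene, 65 °C) then gives 20.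

Step 4. The enol oxygen may capture the bromonium ion instead of the enol carbon, or solvent capture and loss of HBr may compete with cyclization. The fallback sets out from 6 and returns at 7. Compound 6 is converted into its (Z)-silyl enol ether F4 (tBuMe2SiOTf, Et3N, CH2Cl2, 0 °C), whose only nucleophilic site is the β-carbon. Solvolysis in HFIP with 2,6-lutidine should then give 7 by Mukaiyama-type capture of the bromonium ion, the silyl group leaving as the silyl chloride.

Step 3. The strongly basic dianion may eliminate triflic acid from the β-bromo triflate or attack the bromine instead of displacing the triflate. The fallback sets out from 3 and returns at 6. Compound 3 is coupled with CH2=CHCH2MgBr under Li2CuCl4 catalysis (THF, −78 °C) to the terminal alkene (5S)-5-bromo-6-chloro-6-methylhept-1-ene F5. Ozonolysis (O3, CH2Cl2, −78 °C; then PPh3) gives the aldehyde (4S)-4-bromo-5-chloro-5-methylhexanal F6. Roskamp homologation with methyl diazoacetate and SnCl2 (CH2Cl2, 23 °C) gives 6.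

**Further compounds**

F1 | step 13 | (4S)-4-bromo-2-[(3S,4S)-4-bromo-3-chloro-3-methyl-5-(4-methylbenzenesulfonyloxy)pentyl]-3,3-dimethylcyclohex-1-en-1-yl trifluoromethanesulfonate | Cc1ccc(cc1)S(=O)(=O)OC[C@H](Br)[C@@](C)(Cl)CCC1=C(OS(=O)(=O)C(F)(F)F)CC[C@H](Br)C1(C)C
F2 | step 13 | lithium (4S)-4-bromo-2-[(3S,4S)-4-bromo-3-chloro-3-methyl-5-(4-methylbenzenesulfonyloxy)pentyl]-3,3-dimethylcyclohex-1-en-1-olate | [Li+].Cc1ccc(cc1)S(=O)(=O)OC[C@H](Br)[C@@](C)(Cl)CCC1=C([O-])CC[C@H](Br)C1(C)C
F3 | step 13 | (4S,6R,8S,9S)-4,8-dibromo-9-chloro-5,5,9-trimethylspiro[5.5]undecan-1-one | O=C1CC[C@H](Br)C(C)(C)[C@]12CC[C@](C)(Cl)[C@@H](Br)C2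
F4 | step 4 | methyl (2Z,6S)-6-bromo-3-[(tert-butyldimethylsilyl)oxy]-7-chloro-7-methyloct-2-enoate | COC(=O)/C=C(\O[Si](C)(C)C(C)(C)C)CC[C@H](Br)C(C)(C)Cl
F5 | step 3 | (5S)-5-bromo-6-chloro-6-methylhept-1-ene | C=CCC[C@H](Br)C(C)(C)Cl
F6 | step 3 | (4S)-4-bromo-5-chloro-5-methylhexanal | O=CCC[C@H](Br)C(C)(C)Cl
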